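The route rests on cutting the side chain at its lone carbinol carbon C6′ (side-chain atoms counted from ring carbon C3), a CH(OH) flanked only by methylene chains and five CH2 groups away from the benzo-fused δ-lactone ring. This normally electrophilic carbon is used as an α-oxy carbanion: (+)-sparteine-complexed lithiated hexyl 2,4,6-triisopropylbenzoate captures the primary pinacol boronic ester that ends the C1′–C5′ tether of the intact, benzyl-protected dihydroisocoumarin. A stereospecific 1,2-metallate shift forges C5′–C6′ and sets the (S)-carbinol under reagent control, independent of remote C3, which derives from (R)-epichlorohydrin. In-flask C–B oxidation and a final hydrogenolysis complete the route.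

Key step: step 8

Remark: 1,3-bis(benzyloxy)-5-bromobenzene, but-3-en-1-ylmagnesium bromide (THF solution), (+)-sparteine and 2,4,6-triisopropylbenzoic acid are taken as purchasable. The target is (R)-configured at C3 and (S)-configured at C6′.

Step 1
Reactants: 1 (R)-epichlorohydrin; 2 but-3-en-1-ylmagnesium bromide
Product: 3 (R)-1-chlorohept-6-en-2-ol
Conditions: CuI (10 mol%), THF, −40 → −20 °C; aq. NH4Cl
Reagents that add atoms: none
Why: Copper-catalysed Grignard opening of the epoxide (SN2 at the unsubstituted ring carbon) leaves the C–O stereocentre untouched and keeps the C–Cl bond for the next ring closure.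

Step 2
Reactants: 3 (R)-1-chlorohept-6-en-2-ol
Product: 4 (R)-2-(pent-4-en-1-yl)oxirane
Conditions: powdered NaOH, Et2O, rt
Reagents that add atoms: none
Why: Intramolecular Williamson etherification (alkoxide SN2 at the primary CH2Cl) closes the oxirane without involving the stereocentre, so the (R) configuration is carried over.

Step 3
Reactants: 5 1,3-bis(benzyloxy)-5-bromobenzene; 4 (R)-2-(pent-4-en-1-yl)oxirane
Product: 7 (R)-1-[3,5-bis(benzyloxy)phenyl]hept-6-en-2-ol, via arylmagnesium bromide 6 (not isolated)
Conditions: Mg, THF, 50 °C; then CuI (10 mol%), 4, THF, −30 → 0 °C; aq. NH4Cl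
Reagents that add atoms: none
Why: Grignard formation followed by copper-catalysed SN2 opening of the terminal epoxide at its CH2 gives the homobenzylic alcohol, with the (R) centre (the future C3) retained because it is not the site of attack.

Step 4
Reactants: 7 (R)-1-[3,5-bis(benzyloxy)phenyl]hept-6-en-2-ol
Product: 8 (R)-1-[3,5-bis(benzyloxy)-2-bromophenyl]hept-6-en-2-ol
Conditions: NBS (1.0 equiv), MeCN, −20 → 0 °C, dark
Reagents that add atoms: N-bromosuccinimide, O=C1CCC(=O)N1Br
Why: Electrophilic aromatic bromination of the strongly activated resorcinol diether ring should occur ortho to the alkyl chain and para to a benzyloxy group (the site between the two benzyloxy groups is more hindered) and should be much faster at low temperature than attack of NBS on the isolated terminal alkene.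

Step 5
Reactants: 8 (R)-1-[3,5-bis(benzyloxy)-2-bromophenyl]hept-6-en-2-ol
Product: 11 (R)-6,8-bis(benzyloxy)-3-(pent-4-en-1-yl)isochroman-1-one, via dilithio species 9 (not isolated), via hydroxy acid 10 (not isolated)
Conditions: n-BuLi (2.2 equiv), THF, −78 °C; CO2 (g), −78 °C → rt; 1 M HCl; then TsOH·H2O (cat.), toluene, 60 °C
Reagents that add atoms: carbon dioxide, O=C=O
Why: Bromine–lithium exchange on the lithium alkoxide, carboxylation of the aryllithium and acid-catalysed lactonisation of the δ-hydroxy acid (six-membered ring) install C1 without touching C3.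

Step 6
Reactants: 11 (R)-6,8-bis(benzyloxy)-3-(pent-4-en-1-yl)isochroman-1-one
Product: 12 (R)-6,8-bis(benzyloxy)-3-[5-(4,4,5,5-tetramethyl-1,3,2-dioxaborolan-2-yl)pentyl]isochroman-1-one
Conditions: HBpin (1.3 equiv), [Ir(cod)Cl]2 (1.5 mol%), dppm (3 mol%), CH2Cl2, rt
Reagents that add atoms: pinacolborane, CC1(C)OBOC1(C)C
Why: Iridium-catalysed anti-Markovnikov hydroboration of the terminal alkene places boron on the terminal carbon (C5′) and tolerates the lactone and the benzyl ethers.

Step 7
Reactants: 13 hexan-1-ol
Product: 14 hexyl 2,4,6-triisopropylbenzoate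
Conditions: 2,4,6-triisopropylbenzoic acid, PPh3, DIAD, THF, 0 °C → rt
Reagents that add atoms: 2,4,6-triisopropylbenzoic acid, CC(C)c1cc(C(C)C)c(C(=O)O)c(C(C)C)c1
Why: Mitsunobu esterification of the primary alcohol gives the hindered benzoate whose carbonyl directs α-lithiation yet is shielded against attack by s-BuLi.

Step 8
Reactants: 14 hexyl 2,4,6-triisopropylbenzoate; 12 (R)-6,8-bis(benzyloxy)-3-[5-(4,4,5,5-tetramethyl-1,3,2-dioxaborolan-2-yl)pentyl]isochroman-1-one
Product: 18 (R)-6,8-bis(benzyloxy)-3-[(S)-6-hydroxyundecyl]isochroman-1-one, via lithiated benzoate 15 (not isolated), via boronate complex 16 (not isolated), via secondary boronic ester 17 (not isolated)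
Conditions: 14 (1.15 equiv), (+)-sparteine (1.15 equiv), s-BuLi (1.1 equiv), Et2O, −78 °C, 5 h; 12 (1.0 equiv) in Et2O, −78 °C, 2 h; → rt, then 35 °C; then THF, 2 M NaOH/30% H2O2, 0 °C → rt; 1 M HCl work-up
Reagents that add atoms: hydrogen peroxide, OO
Why: s-BuLi/(+)-sparteine removes the pro-R α-proton of 14 to give the configurationally stable, dipole-stabilised (R)-organolithium 15; its carbanionic C6′ adds to the boron of 12 with retention to give boronate 16, and on warming the primary C5′ methylene migrates from boron to C6′ anti-periplanar to the departing triisopropylbenzoate (inversion at C6′) to give secondary boronic ester 17, which alkaline peroxide oxidises with retention to the (S)-alcohol. The closest known reaction type is lithiation–borylation, that is a Matteson-type stereospecific 1,2-metallate rearrangement of the boronate formed from a Hoppe-type sparteine-complexed α-lithiated ester, here uniting two carbons that are both nucleophilic in conventional terms. No ring is closed. The single new stereocentre C6′ is fixed by the sparteine enantiomer alone, and because every later event at that carbon is stereospecific the remote C3 centre has no influence. The step needs chemoselectivity for boron over the lactone carbonyl and over the acidic benzylic C4–H; this should be secured by the very fast ate-complex formation of an unhindered primary pinacol boronic ester at −78 °C, by the lactone being a 2,6-disubstituted, electron-rich benzoate, and by using only a slight excess of 15. Any lactone opened during the basic oxidation should reclose on acidic work-up.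

Step 9
Reactants: 18 (R)-6,8-bis(benzyloxy)-3-[(S)-6-hydroxyundecyl]isochroman-1-one
Product: 19 (R)-6,8-dihydroxy-3-[(S)-6-hydroxyundecyl]isochroman-1-one
Conditions: H2 (1 atm), 10% Pd/C, EtOAc–EtOH, rt
Reagents that add atoms: none
Why: Catalytic hydrogenolysis of the two aryl benzyl ethers leaves the aliphatic secondary alcohol, the lactone (no benzylic C–O bond) and both stereocentres untouched.

Compound list
1 | (R)-epichlorohydrin | ClC[C@H]1CO1 | starting material
2 | but-3-en-1-ylmagnesium bromide | C=CCC[Mg]Br | starting material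
3 | (R)-1-chlorohept-6-en-2-ol | ClC[C@H](O)CCCC=C | intermediate
4 | (R)-2-(pent-4-en-1-yl)oxirane | C=CCCC[C@@H]1CO1 | intermediate
5 | 1,3-bis(benzyloxy)-5-bromobenzene | Brc1cc(OCc2ccccc2)cc(OCc2ccccc2)c1 | starting material
6 | [3,5-bis(benzyloxy)phenyl]magnesium bromide (not isolated) | Br[Mg]c1cc(OCc2ccccc2)cc(OCc2ccccc2)c1 | intermediate
7 | (R)-1-[3,5-bis(benzyloxy)phenyl]hept-6-en-2-ol | C=CCCC[C@@H](O)Cc1cc(OCc2ccccc2)cc(OCc2ccccc2)c1 | intermediate
8 | (R)-1-[3,5-bis(benzyloxy)-2-bromophenyl]hept-6-en-2-ol | C=CCCC[C@@H](O)Cc1cc(OCc2ccccc2)cc(OCc2ccccc2)c1Br | intermediate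
9 | dilithio species: lithium (R)-alkoxide of 8 with lithium in place of bromine (not isolated) | C=CCCC[C@@H](O[Li])Cc1cc(OCc2ccccc2)cc(OCc2ccccc2)c1[Li] | intermediate
10 | 2,4-bis(benzyloxy)-6-[(R)-2-hydroxyhept-6-en-1-yl]benzoic acid (not isolated) | C=CCCC[C@@H](O)Cc1cc(OCc2ccccc2)cc(OCc2ccccc2)c1C(=O)O | intermediate
11 | (R)-6,8-bis(benzyloxy)-3-(pent-4-en-1-yl)isochroman-1-one | C=CCCC[C@@H]1Cc2cc(OCc3ccccc3)cc(OCc3ccccc3)c2C(=O)O1 | intermediate
12 | (R)-6,8-bis(benzyloxy)-3-[5-(4,4,5,5-tetramethyl-1,3,2-dioxaborolan-2-yl)pentyl]isochroman-1-one | CC1(C)OB(CCCCC[C@@H]2Cc3cc(OCc4ccccc4)cc(OCc4ccccc4)c3C(=O)O2)OC1(C)C | intermediate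
13 | hexan-1-ol | CCCCCCO | starting material
14 | hexyl 2,4,6-triisopropylbenzoate | CCCCCCOC(=O)c1c(C(C)C)cc(C(C)C)cc1C(C)C | intermediate
15 | (R)-1-lithiohexyl 2,4,6-triisopropylbenzoate, (+)-sparteine complex (not isolated) | CCCCC[C@@H]([Li])OC(=O)c1c(C(C)C)cc(C(C)C)cc1C(C)C | intermediate
16 | lithium boronate complex of 15 and 12, boron on C6′ with retention (not isolated) | [Li+].CCCCC[C@@H]([B-]1(CCCCC[C@@H]2Cc3cc(OCc4ccccc4)cc(OCc4ccccc4)c3C(=O)O2)OC(C)(C)C(C)(C)O1)OC(=O)c1c(C(C)C)cc(C(C)C)cc1C(C)C | intermediate
17 | (R)-6,8-bis(benzyloxy)-3-[(S)-6-(4,4,5,5-tetramethyl-1,3,2-dioxaborolan-2-yl)undecyl]isochroman-1-one (not isolated) | CCCCC[C@H](B1OC(C)(C)C(C)(C)O1)CCCCC[C@@H]1Cc2cc(OCc3ccccc3)cc(OCc3ccccc3)c2C(=O)O1 | intermediate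
18 | (R)-6,8-bis(benzyloxy)-3-[(S)-6-hydroxyundecyl]isochroman-1-one | CCCCC[C@H](O)CCCCC[C@@H]1Cc2cc(OCc3ccccc3)cc(OCc3ccccc3)c2C(=O)O1 | intermediate
19 | (R)-6,8-dihydroxy-3-[(S)-6-hydroxyundecyl]isochroman-1-one | CCCCC[C@H](O)CCCCC[C@@H]1Cc2cc(O)cc(O)c2C(=O)O1 | target

Total step count: 9. Longest linear sequence: 8 (steps 1–6, 8, 9).

Steps most likely to fail

1. Step 8. The α-oxy organolithium may add to the lactone carbonyl, or deprotonate benzylic C4–H with β-elimination of the carboxylate (ring opening), before it is captured by boron. Incomplete or too-warm lithiation would also erode configurational purity at C6′, and the resulting remote epimer would be hard to remove. Fallback, setting out from 11 and returning at 18: hydroboration of the alkene with diethylborane (from BH3·SMe2 and Et3B) should give the alkyl(diethyl)borane F1. Boron–zinc exchange with Et2Zn, with removal of the volatiles, should give the bis(alkyl)zinc F2. Catalytic asymmetric addition of F2 to hexanal follows, using Ti(OiPr)4 and (1S,2S)-1,2-bis(trifluoromethanesulfonamido)cyclohexane (8 mol%) in toluene at −20 °C. This ligand antipode is chosen to deliver the alkyl group to the Re face of the aldehyde, by analogy with the Si-face ethylation of benzaldehyde under the (1R,2R) ligand. The step forms the same C5′–C6′ bond under lactone-tolerant conditions and gives 18 directly.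

2. Step 4. Electrophilic bromine may be consumed by the terminal alkene, assisted by the free hydroxyl (6-exo bromoetherification), or the ring may be brominated twice. Fallback, setting out from 7 and returning at 11 (bypassing 8 and step 5): Vilsmeier–Haack formylation (POCl3, DMF, 0 °C → rt) should formylate the same ring position and convert the hydroxyl into its formate, giving the formate aldehyde F3. K2CO3 in aqueous MeOH cleaves the formate, and the hydroxy aldehyde closes to the lactol F4. Oxidation of the lactol (TEMPO/PhI(OAc)2, CH2Cl2) gives 11.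

3. Step 5. The aryllithium may be protonated prematurely, may metalate a benzyl ether CH2, or may be alkylated by the butyl bromide formed in the exchange. Fallback, setting out from 8 and returning at 11: palladium-catalysed carbonylative lactonisation (Pd(OAc)2, Xantphos, CO 1 atm, Et3N, toluene, 90 °C), in which the acyl-palladium is trapped by the pendant hydroxyl; no organolithium is involved and no new compound is made (F0).

Further compounds
F1 | step 8 | diethyl{5-[(R)-6,8-bis(benzyloxy)-1-oxoisochroman-3-yl]pentyl}borane | CCB(CC)CCCCC[C@@H]1Cc2cc(OCc3ccccc3)cc(OCc3ccccc3)c2C(=O)O1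
F2 | step 8 | bis{5-[(R)-6,8-bis(benzyloxy)-1-oxoisochroman-3-yl]pentyl}zinc | [Zn](CCCCC[C@@H]1Cc2cc(OCc3ccccc3)cc(OCc3ccccc3)c2C(=O)O1)CCCCC[C@@H]1Cc2cc(OCc3ccccc3)cc(OCc3ccccc3)c2C(=O)O1
F3 | step 4 | (R)-1-[3,5-bis(benzyloxy)-2-formylphenyl]hept-6-en-2-yl formate | C=CCCC[C@@H](OC=O)Cc1cc(OCc2ccccc2)cc(OCc2ccccc2)c1C=O
F4 | step 4 | (3R)-6,8-bis(benzyloxy)-3-(pent-4-en-1-yl)isochroman-1-ol (C1 epimers) | C=CCCC[C@@H]1Cc2cc(OCc3ccccc3)cc(OCc3ccccc3)c2C(O)O1
F0 | step 5 | none | none
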